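A direct plan would start from two preformed pentylresorcinol rings and join them by esterification.
1,3-Dimethoxy-5-pentylbenzene A1 would be chlorinated by lithiation, formylated, demethylated next to the formyl group and oxidised to 3-chloro-2-hydroxy-4-methoxy-6-pentylbenzoic acid A2.
A2 would be esterified with 2,4-dihydroxy-6-pentylbenzaldehyde A3 to the depside aldehyde A4, and oxidation of the formyl group would end the route.
Its first weak point would be the four-step relay of functional groups that only adds Cl and CO2H to ring A, on a ring whose pentyl chain already cost a cross-coupling: many steps for little gain in complexity.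
Its second would be the aroylation of a phenol by a benzoic acid with both ortho positions occupied and a free ortho hydroxyl: the site of acylation would rest on hydrogen bonding alone and the acid could condense with itself.
Its third would be the closing chlorite oxidation on the complete depside: hypochlorous acid would meet an electron-rich phenol ring with two free positions on the most precious material.
No ring closure or stereocentre would be at stake; the cost would lie in step count and late selectivity.

Plan of the new route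
No bond between the rings is cut first. Ring A is cut at C1–C2 and C5–C6 (retro-Diels–Alder).
C1, C6, the pentyl chain and the ester carbon then come from oct-2-ynoic acid; C2–C5 with both oxygens come from 2-chlorodimedone, whose C2 already carries the chlorine between the two carbonyls.
Ring B is cut the same way into oct-2-ynoate and dimedone, so both rings come from one C8 acid.
Ring B arises first; its free 4-OH is acylated with the unhindered ynoic acid, and ring A is then grown on that ester.
The hindered aroylation, the late aldehyde oxidation and every ring halogenation or formylation disappear; the end game is one O-methylation and a neutral deallylation.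

Key step: step 6

Remark: the target has no stereocentre; oct-2-ynoic acid, dimedone and 2-chloro-5,5-dimethylcyclohexane-1,3-dione are taken as purchasable.

Step 1
Reactants: 1 oct-2-ynoic acid; 2 allyl bromide (3-bromoprop-1-ene)
Product: 3 prop-2-en-1-yl oct-2-ynoate
Conditions: KHCO3 (1.5 equiv), 2 (1.3 equiv), DMF, rt, 16 h
Reagents that add atoms: none
Why: SN2 O-alkylation of the potassium carboxylate; bicarbonate is too weak a base to isomerise the 2-ynoate to the allenoate, and the allyl ester is chosen because it can be removed at the end under neutral zerovalent-palladium catalysis.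

Step 2
Reactants: 4 dimedone (5,5-dimethylcyclohexane-1,3-dione)
Product: 6 5,5-dimethyl-1,3-bis(trimethylsilyloxy)cyclohexa-1,3-diene, via silyl enol ether 5 (not isolated)
Conditions: TMSCl (1.2 equiv), Et3N (1.3 equiv), THF, rt, 2 h, filter under argon; then LDA (1.1 equiv), THF, −78 °C, 1 h; TMSCl (1.2 equiv), −78 °C → rt; pentane, filter, bulb-to-bulb distillation
Reagents that add atoms: chlorotrimethylsilane C[Si](C)(C)Cl (both Me3Si groups)
Why: O-silylation of the enolised dione gives the vinylogous silyl ester 5, and kinetic deprotonation at its α' methylene followed by O-silylation (silyl enol ether formation) should give the s-cis-locked 1,3-dioxygenated diene.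

Step 3
Reactants: 3 prop-2-en-1-yl oct-2-ynoate; 6 5,5-dimethyl-1,3-bis(trimethylsilyloxy)cyclohexa-1,3-diene
Product: 9 prop-2-en-1-yl 2,4-dihydroxy-6-pentylbenzoate, via bicyclooctadiene adduct 7 (not isolated), via disilyl ether 8 (not isolated)
Conditions: 6 (2.0 equiv), neat, sealed tube, argon, 150 °C, 36 h; then 1 M HCl, THF, rt, 1 h
Reagents that add atoms: none
Why: Diels–Alder reaction of the electron-rich diene with the 2-alkynoate (CH terminus of the diene to the pentyl-bearing β-carbon), then Alder–Rickert cycloreversion with loss of isobutene and acidic cleavage of the aryl silyl ethers, a sequence with close precedent for 2-alkynoate esters.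

Step 4
Reactants: 9 prop-2-en-1-yl 2,4-dihydroxy-6-pentylbenzoate; 1 oct-2-ynoic acid
Product: 10 prop-2-en-1-yl 2-hydroxy-4-(oct-2-ynoyloxy)-6-pentylbenzoate
Conditions: 1 (1.1 equiv), DCC (1.15 equiv), DMAP (5 mol %), CH2Cl2, −20 → 0 °C, 3 h
Reagents that add atoms: none
Why: Steglich esterification at the only unchelated phenol (the 2-OH is hydrogen-bonded to the ester carbonyl); the acyl carbon of the alkynoic acid is unhindered, so the future depside ester bond is made before its two ortho substituents exist.

Step 5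
Reactants: 11 2-chlorodimedone (2-chloro-5,5-dimethylcyclohexane-1,3-dione)
Product: 13 2-chloro-5,5-dimethyl-1,3-bis(trimethylsilyloxy)cyclohexa-1,3-diene, via silyl enol ether 12 (not isolated)
Conditions: TMSCl (1.2 equiv), Et3N (1.3 equiv), THF, 0 °C → rt, 2 h, filter under argon; then LDA (1.1 equiv), THF, −78 °C, 1 h; TMSCl (1.2 equiv), −78 °C → rt; pentane, filter, bulb-to-bulb distillation, use at once
Reagents that add atoms: chlorotrimethylsilane C[Si](C)(C)Cl (both Me3Si groups)
Why: Same double silyl enol ether formation as in step 2; the chlorine is vinylic in 12 and inert to the amide base, and the symmetry of the dione allows only one diene, with the chlorine on the carbon between the two oxygens.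

Step 6
Reactants: 10 prop-2-en-1-yl 2-hydroxy-4-(oct-2-ynoyloxy)-6-pentylbenzoate; 13 2-chloro-5,5-dimethyl-1,3-bis(trimethylsilyloxy)cyclohexa-1,3-diene
Product: 16 prop-2-en-1-yl 4-[(3-chloro-2,4-dihydroxy-6-pentylbenzoyl)oxy]-2-hydroxy-6-pentylbenzoate, via bicyclooctadiene adduct 14 (not isolated), via disilyl ether 15 (not isolated)
Conditions: 13 (3.0 equiv), neat, sealed tube, argon, 160 °C, 48 h; then 1 M HCl, THF, rt, 1 h
Reagents that add atoms: none
Why: Thermal normal-electron-demand Diels–Alder reaction between the s-cis-locked, doubly oxygenated diene 13 and the electron-poor C≡C of aryl ynoate 10 gives bicyclo[2.2.2]octa-2,5-diene 14, which at the same temperature undergoes cycloreversion (Alder–Rickert reaction), ejecting its saturated CMe2–CH2 bridge as isobutene and leaving ring A aromatic. The closest known reaction type is the cycloaddition and isobutene extrusion of 2-alkynoate esters with the chlorine-free diene 6 to give 6-alkyl-2,4-dihydroxybenzoates, as used in step 3; only the vinylic chlorine on C2 of the diene is new. Ring A closes by two C–C bonds (C1–C2 and C5–C6 of ring A) formed in one suprafacial six-centre transition state and is aromatised by the retro-[4+2] step, not by oxidation. The two bridgehead centres of 14 form as a racemate and vanish with the bridge, so no stereocontrol is needed. The selectivity needed is regiochemical: the unsubstituted diene terminus C4, the β-carbon of the C3 silyl enol ether and the site of the largest HOMO coefficient, should bond to the pentyl-bearing β-carbon of the ynoate while the silyloxy-bearing C1 bonds to the α-carbon, which fixes OH at C2, Cl at C3, oxygen at C4 and pentyl at C6, and the symmetric diene allows no further isomer. The allyl ester alkene and ring B are unactivated toward the electron-rich diene, and any silyl group taken up by the chelated ring B hydroxyl from excess 13 is lost in the same acidic work-up that frees the two ring A phenols.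

Step 7
Reactants: 16 prop-2-en-1-yl 4-[(3-chloro-2,4-dihydroxy-6-pentylbenzoyl)oxy]-2-hydroxy-6-pentylbenzoate
Product: 17 prop-2-en-1-yl 4-[(3-chloro-2-hydroxy-4-methoxy-6-pentylbenzoyl)oxy]-2-hydroxy-6-pentylbenzoate
Conditions: MeI (1.2 equiv), K2CO3 (1.1 equiv), acetone, rt, 6 h
Reagents that add atoms: iodomethane CI (O-methyl carbon)
Why: Williamson ether synthesis at the 4-OH of ring A, which is acidified by the ortho chlorine and the para ester and is the only phenol not hydrogen-bonded to a carbonyl, so it alone should be deprotonated by carbonate and methylated.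

Step 8
Reactants: 17 prop-2-en-1-yl 4-[(3-chloro-2-hydroxy-4-methoxy-6-pentylbenzoyl)oxy]-2-hydroxy-6-pentylbenzoate
Product: 18 4-[(3-chloro-2-hydroxy-4-methoxy-6-pentylbenzoyl)oxy]-2-hydroxy-6-pentylbenzoic acid
Conditions: Pd(PPh3)4 (5 mol %), sodium p-toluenesulfinate (1.5 equiv), THF/MeOH 1:1, rt, 1 h; then 1 M HCl
Reagents that add atoms: none
Why: Tsuji–Trost deallylation: zerovalent palladium ionises the allyl ester to a π-allyl complex and the sulfinate takes the allyl group as a sulfone, under neutral conditions that should spare the aryl ester, the aryl chloride and the free phenols.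

Compound list
1 | oct-2-ynoic acid | CCCCCC#CC(=O)O | starting material
2 | allyl bromide (3-bromoprop-1-ene) | C=CCBr | starting material
3 | prop-2-en-1-yl oct-2-ynoate | CCCCCC#CC(=O)OCC=C | intermediate
4 | dimedone (5,5-dimethylcyclohexane-1,3-dione) | CC1(C)CC(=O)CC(=O)C1 | starting material
5 | 5,5-dimethyl-3-(trimethylsilyloxy)cyclohex-2-en-1-one | CC1(C)CC(=O)C=C(O[Si](C)(C)C)C1 | intermediate
6 | 5,5-dimethyl-1,3-bis(trimethylsilyloxy)cyclohexa-1,3-diene | C[Si](C)(C)OC1=CC(O[Si](C)(C)C)=CC(C)(C)C1 | intermediate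
7 | prop-2-en-1-yl 8,8-dimethyl-3-pentyl-1,5-bis(trimethylsilyloxy)bicyclo[2.2.2]octa-2,5-diene-2-carboxylate (racemic, centres lost on cycloreversion) | C=CCOC(=O)C1=C(CCCCC)C2C(O[Si](C)(C)C)=CC1(O[Si](C)(C)C)CC2(C)C | intermediate
8 | prop-2-en-1-yl 6-pentyl-2,4-bis(trimethylsilyloxy)benzoate | C=CCOC(=O)c1c(CCCCC)cc(O[Si](C)(C)C)cc1O[Si](C)(C)C | intermediate
9 | prop-2-en-1-yl 2,4-dihydroxy-6-pentylbenzoate | C=CCOC(=O)c1c(CCCCC)cc(O)cc1O | intermediate
10 | prop-2-en-1-yl 2-hydroxy-4-(oct-2-ynoyloxy)-6-pentylbenzoate | C=CCOC(=O)c1c(CCCCC)cc(OC(=O)C#CCCCCC)cc1O | intermediate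
11 | 2-chlorodimedone (2-chloro-5,5-dimethylcyclohexane-1,3-dione) | CC1(C)CC(=O)C(Cl)C(=O)C1 | starting material
12 | 2-chloro-5,5-dimethyl-3-(trimethylsilyloxy)cyclohex-2-en-1-one | CC1(C)CC(=O)C(Cl)=C(O[Si](C)(C)C)C1 | intermediate
13 | 2-chloro-5,5-dimethyl-1,3-bis(trimethylsilyloxy)cyclohexa-1,3-diene | C[Si](C)(C)OC1=C(Cl)C(O[Si](C)(C)C)=CC(C)(C)C1 | intermediate
14 | 3-hydroxy-5-pentyl-4-[(prop-2-en-1-yloxy)carbonyl]phenyl 6-chloro-8,8-dimethyl-3-pentyl-1,5-bis(trimethylsilyloxy)bicyclo[2.2.2]octa-2,5-diene-2-carboxylate (racemic, centres lost on cycloreversion) | C=CCOC(=O)c1c(CCCCC)cc(OC(=O)C2=C(CCCCC)C3C(O[Si](C)(C)C)=C(Cl)C2(O[Si](C)(C)C)CC3(C)C)cc1O | intermediate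
15 | prop-2-en-1-yl 4-{[3-chloro-6-pentyl-2,4-bis(trimethylsilyloxy)benzoyl]oxy}-2-hydroxy-6-pentylbenzoate | C=CCOC(=O)c1c(CCCCC)cc(OC(=O)c2c(CCCCC)cc(O[Si](C)(C)C)c(Cl)c2O[Si](C)(C)C)cc1O | intermediate
16 | prop-2-en-1-yl 4-[(3-chloro-2,4-dihydroxy-6-pentylbenzoyl)oxy]-2-hydroxy-6-pentylbenzoate | C=CCOC(=O)c1c(CCCCC)cc(OC(=O)c2c(CCCCC)cc(O)c(Cl)c2O)cc1O | intermediate
17 | prop-2-en-1-yl 4-[(3-chloro-2-hydroxy-4-methoxy-6-pentylbenzoyl)oxy]-2-hydroxy-6-pentylbenzoate | C=CCOC(=O)c1c(CCCCC)cc(OC(=O)c2c(CCCCC)cc(OC)c(Cl)c2O)cc1O | intermediate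
18 | 4-[(3-chloro-2-hydroxy-4-methoxy-6-pentylbenzoyl)oxy]-2-hydroxy-6-pentylbenzoic acid | CCCCCc1cc(OC(=O)c2c(CCCCC)cc(OC)c(Cl)c2O)cc(O)c1C(=O)O | target

Total step count: 8. Longest linear sequence: 6 steps (1, 3, 4, 6, 7, 8); steps 2 and 5 are one-step side branches that supply the two dienes.

Steps most likely to fail

Step 6. The chlorine on C2 of diene 13 lowers the energy of its highest occupied orbital, so the cycloaddition may run too slowly to outpace thermal silyl loss and decomposition of the diene. The fallback sets out from 10 and uses the chlorine-free diene 6 under the conditions of step 3, the pairing with the closest precedent. It would pass through the bicyclooctadiene adduct F1 and the disilyl ether F2 and give, after acidic work-up, prop-2-en-1-yl 4-[(2,4-dihydroxy-6-pentylbenzoyl)oxy]-2-hydroxy-6-pentylbenzoate F3. Methylation as in step 7 would give prop-2-en-1-yl 2-hydroxy-4-[(2-hydroxy-4-methoxy-6-pentylbenzoyl)oxy]-6-pentylbenzoate F4. Amine-directed ortho-chlorination of the ring A phenol (SO2Cl2 1.0 equiv, 2,2,6,6-tetramethylpiperidine 10 mol %, toluene, 0 °C) should then place the chlorine at C3, next to the free hydroxyl; any C5 isomer would be removed by chromatography. The fallback comes back to the route at 17.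

Step 5. The mono silyl ether 12 is the vinylogous silyl ester of a very acidic dione and may hand its silyl group to the amide base instead of being deprotonated, or 13 may not survive isolation. The fallback sets out from 11 and comes back at 16.
- Vinylogous esterification (MeOH, catalytic TsOH, toluene, reflux with removal of water) would give the robust 2-chloro-3-methoxy-5,5-dimethylcyclohex-2-en-1-one F5.
- Kinetic α' deprotonation (LDA, THF, −78 °C) and TMSCl would give 2-chloro-1-methoxy-5,5-dimethyl-3-(trimethylsilyloxy)cyclohexa-1,3-diene F6.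
- Cycloaddition of F6 with 10 as in step 6 would put the methoxy-bearing terminus next to the ester carbon. It would lead through the bicyclooctadiene adduct F7 and the silyl ether F8 to prop-2-en-1-yl 4-[(3-chloro-4-hydroxy-2-methoxy-6-pentylbenzoyl)oxy]-2-hydroxy-6-pentylbenzoate F9.
- BCl3 (CH2Cl2, −78 → 0 °C) would then cleave the methyl ether ortho to the ester carbonyl by chelation, through the aryl dichloroborinate F10, and water would set free 16.

Step 7. Methylation may spread from the ring A 4-OH to the two chelated hydroxyls once more than one phenoxide is present, leaving mixtures of ethers. The fallback sets out from 16 and methylates all three phenols on purpose (MeI in excess, K2CO3, acetone, reflux) to prop-2-en-1-yl 4-[(3-chloro-2,4-dimethoxy-6-pentylbenzoyl)oxy]-2-methoxy-6-pentylbenzoate F11. BCl3 (2.5 equiv, CH2Cl2, −78 → 0 °C) would then cleave only the two methyl ethers that can chelate to an ester carbonyl, through the bis(dichloroborinate) F12, and water would return the route at 17 with the 4-methoxy group intact.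

Further compounds
F1 | step 6 | 3-hydroxy-5-pentyl-4-[(prop-2-en-1-yloxy)carbonyl]phenyl 8,8-dimethyl-3-pentyl-1,5-bis(trimethylsilyloxy)bicyclo[2.2.2]octa-2,5-diene-2-carboxylate (racemic) | C=CCOC(=O)c1c(CCCCC)cc(OC(=O)C2=C(CCCCC)C3C(O[Si](C)(C)C)=CC2(O[Si](C)(C)C)CC3(C)C)cc1O
F2 | step 6 | prop-2-en-1-yl 2-hydroxy-6-pentyl-4-{[6-pentyl-2,4-bis(trimethylsilyloxy)benzoyl]oxy}benzoate | C=CCOC(=O)c1c(CCCCC)cc(OC(=O)c2c(CCCCC)cc(O[Si](C)(C)C)cc2O[Si](C)(C)C)cc1O
F3 | step 6 | prop-2-en-1-yl 4-[(2,4-dihydroxy-6-pentylbenzoyl)oxy]-2-hydroxy-6-pentylbenzoate | C=CCOC(=O)c1c(CCCCC)cc(OC(=O)c2c(CCCCC)cc(O)cc2O)cc1O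
F4 | step 6 | prop-2-en-1-yl 2-hydroxy-4-[(2-hydroxy-4-methoxy-6-pentylbenzoyl)oxy]-6-pentylbenzoate | C=CCOC(=O)c1c(CCCCC)cc(OC(=O)c2c(CCCCC)cc(OC)cc2O)cc1O
F5 | step 5 | 2-chloro-3-methoxy-5,5-dimethylcyclohex-2-en-1-one | COC1=C(Cl)C(=O)CC(C)(C)C1
F6 | step 5 | 2-chloro-1-methoxy-5,5-dimethyl-3-(trimethylsilyloxy)cyclohexa-1,3-diene | COC1=C(Cl)C(O[Si](C)(C)C)=CC(C)(C)C1
F7 | step 5 | 3-hydroxy-5-pentyl-4-[(prop-2-en-1-yloxy)carbonyl]phenyl 6-chloro-1-methoxy-8,8-dimethyl-3-pentyl-5-(trimethylsilyloxy)bicyclo[2.2.2]octa-2,5-diene-2-carboxylate (racemic) | C=CCOC(=O)c1c(CCCCC)cc(OC(=O)C2=C(CCCCC)C3C(O[Si](C)(C)C)=C(Cl)C2(OC)CC3(C)C)cc1O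
F8 | step 5 | prop-2-en-1-yl 4-{[3-chloro-2-methoxy-6-pentyl-4-(trimethylsilyloxy)benzoyl]oxy}-2-hydroxy-6-pentylbenzoate | C=CCOC(=O)c1c(CCCCC)cc(OC(=O)c2c(CCCCC)cc(O[Si](C)(C)C)c(Cl)c2OC)cc1O
F9 | step 5 | prop-2-en-1-yl 4-[(3-chloro-4-hydroxy-2-methoxy-6-pentylbenzoyl)oxy]-2-hydroxy-6-pentylbenzoate | C=CCOC(=O)c1c(CCCCC)cc(OC(=O)c2c(CCCCC)cc(O)c(Cl)c2OC)cc1O
F10 | step 5 | prop-2-en-1-yl 4-({3-chloro-2-[(dichloroboranyl)oxy]-4-hydroxy-6-pentylbenzoyl}oxy)-2-hydroxy-6-pentylbenzoate | C=CCOC(=O)c1c(CCCCC)cc(OC(=O)c2c(CCCCC)cc(O)c(Cl)c2OB(Cl)Cl)cc1O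
F11 | step 7 | prop-2-en-1-yl 4-[(3-chloro-2,4-dimethoxy-6-pentylbenzoyl)oxy]-2-methoxy-6-pentylbenzoate | C=CCOC(=O)c1c(CCCCC)cc(OC(=O)c2c(CCCCC)cc(OC)c(Cl)c2OC)cc1OC
F12 | step 7 | prop-2-en-1-yl 4-({3-chloro-2-[(dichloroboranyl)oxy]-4-methoxy-6-pentylbenzoyl}oxy)-2-[(dichloroboranyl)oxy]-6-pentylbenzoate | C=CCOC(=O)c1c(CCCCC)cc(OC(=O)c2c(CCCCC)cc(OC)c(Cl)c2OB(Cl)Cl)cc1OB(Cl)Cl
A1 | direct plan | 1,3-dimethoxy-5-pentylbenzene | CCCCCc1cc(OC)cc(OC)c1
A2 | direct plan | 3-chloro-2-hydroxy-4-methoxy-6-pentylbenzoic acid | CCCCCc1cc(OC)c(Cl)c(O)c1C(=O)O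
A3 | direct plan | 2,4-dihydroxy-6-pentylbenzaldehyde | CCCCCc1cc(O)cc(O)c1C=O
A4 | direct plan | 4-formyl-3-hydroxy-5-pentylphenyl 3-chloro-2-hydroxy-4-methoxy-6-pentylbenzoate | CCCCCc1cc(OC(=O)c2c(CCCCC)cc(OC)c(Cl)c2O)cc(O)c1C=O
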